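Locants follow cyclopenta[c]pyridine (C1, N2, C3, C4, C4a, C5, C6, C7, C7a). Ring A is the piperidine, ring B the cyclopentane, ring C the cyclobutane. Nothing here has been run; every outcome is an expectation.

## Analysis of the target

The target is a diester. Two identical (4R,4aS,6R,7S,7aR)-2,4,7-trimethyloctahydro-1H-cyclopenta[c]pyridin-6-yl units are bound through their C6 oxygen to the 1,3-carboxyl groups of a 2,4-bis(4-hydroxyphenyl)cyclobutane (ring C) of α-truxillic configuration: carboxyls mutually trans, aryls mutually trans, each carboxyl cis to one aryl. Each alkaloid unit is a cis-fused bicycle of ring A (N2, C1, C3, C4, C4a, C7a) and ring B (C4a, C5, C6, C7, C7a) with five contiguous stereocentres. The hydrogens at C4, C4a and C7a are mutually cis, the C7 methyl sits on the convex face (cis to H7a), and the C6 oxygen is cis to that methyl. Ring C is centrosymmetric and achiral, so ten of the fourteen stereocentres, and all absolute configuration, lie in the alkaloid units; one enantiopure alcohol used twice is sufficient. Sensitive points are the two hindered secondary esters with epimerisable α-carbons on ring C, the free phenols, the two basic tertiary amines, and the cyclobutane itself, which can undergo photochemical cycloreversion. The difficulty is the stereopentad of the bicycle together with a twofold esterification at a crowded secondary carbon. The strategy rests on ring A: a piperidine with all-cis hydrogens at C4, C4a and C7a is what one-face hydrogenation of a 4-methylcyclopenta[c]pyridine leaves behind, and that pyridine is the dehydrated cycloadduct of a 5-alkyloxazole and a tethered alkene.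

## Retrosynthetic reasoning

29 to 28. The phenols are unmasked last. The two aryl O–benzyl bonds are cut because their hydrogenolysis leaves esters, amines and ring C alone, while the free phenols would compete as nucleophiles in the ester-forming step.

28 to 23 and 27. Both C6–O bonds are cut on the alkyl side, not at the acyl carbon. The reason is that reduction of ketone 22 most naturally gives the concave 6S alcohol 23, and an esterification with inversion turns exactly this epimer into the required 6R ester. The cut is convergent and uses the symmetry of diacid 27, whose two carboxyl groups are equivalent. The forward reaction has to invert a hindered secondary carbon twice without elimination.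

27 to 25 to 24. Ring C is opened across the two C–C bonds of a head-to-tail [2+2] dimerisation, leading to two molecules of cinnamic acid 24. No other cut gives all four cyclobutane centres in one operation. Protection follows dimerisation because the packing of the free acid fixes the α arrangement in 25.

23 to 22, 21, 20 and 19. The C6 alcohol is traced to the ketone so that C7 becomes epimerisable. In 23 the C7 methyl is on the convex face, the thermodynamically preferred side; in 19 it is on the concave face together with the C6 silyloxy group. This cis pair is carried on purpose with the "wrong" configuration: both groups block one face of the flat precursor and are corrected afterwards, C7 by equilibration and C6 by reduction and later inversion.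

19 to 18 to 17. Six hydrogens are removed from ring A and the N-methyl bond is cut. C4, C4a and C7a become sp2, and the forward hydrogenation must return all three from the face opposite to the C6/C7 pair. This reduces the stereochemical problem of the bicycle to two centres.

17 to 14. This is the key disconnection: C7a–C4a and C3–C4 are cut and the elements of water are put back, which turns the pyridine into a 5-alkyloxazole carrying a cis-alkene three carbons away. Other pyridine disconnections would need a functionalised cyclopentane first; this one opens rings A and B together to an acyclic chain whose only stereocentres are C6 and C7. The forward step must form two C–C bonds and aromatise without disturbing that pair.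

14 to 12 and 13, then 12 to 11 to 10. The alkene is cut at its double bond into aldehyde 12 and the two-carbon phosphonium salt 13. The aldehyde comes from primary alcohol 11 and its benzyl ether 10. The alkene is introduced late so that it never meets a hydrogenation catalyst.

10 to 7 and 8. The oxazole is cut at C4–C5 and O1–C2, which returns aldehyde 7 and isocyanide 8. The aldehyde carbon becomes C7a, so no carbon is wasted.

7 to 6, 5, 4, 3, and 3 to 1 and 2. The anti methyl/oxygen pair of the chain becomes the cis pair on ring B. The C7–methyl bond is cut at the carbon α to the ester (5 to 4), where the neighbouring carbinol directs the alkylation, and the C6 carbinol is traced to β-keto ester 3, where a catalyst sets the absolute configuration. Keto ester 3 comes from 1 and 2 by γ-alkylation.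

## Alternatives that were turned down

Alternative 1: Ring C is kept and its two aryl–carbon bonds (C2–aryl, C4–aryl) are cut. In the forward direction the trans-1,3-bis(8-quinolinylamide) A1 would be arylated twice with aryl iodide A2 under Pd(OAc)2 (divalent palladium) and AgOAc, each amide guiding the metal to a cis β-C–H bond, to give diamide A3.
- For it: the outcome does not depend on crystal packing, the aryl groups are modular, and the directing geometry (aryl cis to the guiding amide) matches the α arrangement. On independence from the solid state it is the stronger plan.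
- Against it: the second arylation must occur at the other methylene under the other amide; double arylation under one amide or at one carbon would compete. The two hindered amides must then be cleaved to the diacid without epimerising the α-carbons, which usually needs forcing or activating conditions. That makes about five steps to reach 27, against two from 24.
- Comparison: it spends its key step on the half of the molecule that carries no absolute stereochemistry and leaves the alkaloid unit unsolved. The chosen strategy gives ring C in one step and puts its effort into rings A and B.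

Alternative 2: Ring B is cut at C4a–C5. The methyl ketone enolate of dihydropyridinone A4 would add in a 5-exo-trig conjugate addition to C4a under catalytic KOtBu and give the cis-fused keto lactam A5.
- For it: A5 already has the C6 ketone, the N-methyl group and the final C7 configuration, so it is only a lactam reduction and a ketone reduction away from 23. After the key step it is clearly shorter than the chosen route, which needs desilylation, oxidation and epimerisation.
- Against it: A4 needs the vicinal C7/C7a pair set with absolute control on a side chain of a dihydropyridinone, which costs the steps saved later. The acceptor is an α-methyl unsaturated lactam, a weak electrophile whose β-carbon becomes a tertiary centre. The base must deprotonate the methyl group and not C7, whose enolisation would erase that centre. C4 is fixed only by protonation of the lactam enolate under reversible conditions, with no element that secures the required H4/H4a cis relation.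
- Comparison: the chosen strategy sets C4, C4a and C7a in a single hydrogenation with a clear facial bias and closes both rings by a precedented cycloaddition; it pays for this with the C6/C7 correction.

Alternative 3: One C–C bond of ring C is cut and traced to the two C–N bonds of a pyrrolidine. NH-pyrrolidine A6 would be N-aminated by the iodonitrene formed from PhI(OH)OTs and ammonium carbamate; the 1,1-diazene extrudes nitrogen and the 1,4-biradical closes to cyclobutane diester A7.
- For it: no photochemistry and no reliance on packing, and pyrrolidines of this substitution pattern are one cycloaddition away from simple components.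
- Against it: the α arrangement requires the 2,5-trans pyrrolidine (2,3-cis, 3,4-trans, 4,5-cis), whereas the usual AgOAc-templated azomethine ylide cycloaddition gives 2,5-cis. The biradical is stabilised at both ends (ester and aryl) and can fragment to two alkenes or lose configuration. A7 is a diester that still has to be hydrolysed without epimerisation.
- Comparison: as with Alternative 1, it addresses the easy half, in at least four steps to 27 against two.

Key step: step 10

Remark on the chemistry: crystalline 24 is assumed to pack head-to-tail so that its photodimer is the α-truxillic acid, and RuCl2[(S)-BINAP] is assumed to give the (S)-carbinol as with simple β-keto esters.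

## Route

Step 1
Reactants: 1 ethyl acetoacetate; 2 benzyl chloromethyl ether
Product: 3 ethyl 5-(benzyloxy)-3-oxopentanoate
Conditions: NaH, THF, 0 °C; n-BuLi, 0 °C; then 2, −78 °C to 0 °C; dil. HCl quench
Reagents that add atoms: none
Why: Alkylation of the acetoacetate dianion; after the second deprotonation the terminal γ-carbon is the most nucleophilic site, so the reactive chloromethyl ether is attacked only there. No stereocentre is formed.

Step 2
Reactants: 3 ethyl 5-(benzyloxy)-3-oxopentanoate
Product: 4 ethyl (3S)-5-(benzyloxy)-3-hydroxypentanoate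
Conditions: RuCl2[(S)-BINAP] (0.5 mol %), H2 (4 atm), EtOH, 80 °C
Reagents that add atoms: none
Why: Noyori asymmetric hydrogenation of a β-keto ester; ketone and ester chelate divalent ruthenium and the (S)-BINAP ligand leaves open the face that should give the (S)-carbinol (future C6). The benzyl ether is inert to this homogeneous catalyst.

Step 3
Reactants: 4 ethyl (3S)-5-(benzyloxy)-3-hydroxypentanoate
Product: 5 ethyl (2S,3S)-5-(benzyloxy)-3-hydroxy-2-methylpentanoate
Conditions: LiN(iPr)2 (2.2 equiv), THF, −50 to −20 °C; MeI, DMPU, −78 to 0 °C; aq. NH4Cl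
Reagents that add atoms: iodomethane, CI
Why: Fráter–Seebach alkylation; the dianion is a rigid lithium chelate and iodomethane should approach the enolate face anti to the C3 side chain, giving the 2,3-anti product. This sets the future C7 relative to C6.

Step 4
Reactants: 5 ethyl (2S,3S)-5-(benzyloxy)-3-hydroxy-2-methylpentanoate
Product: 6 ethyl (2S,3S)-5-(benzyloxy)-3-[(tert-butyldimethylsilyl)oxy]-2-methylpentanoate
Conditions: TBSOTf, 2,6-lutidine, CH2Cl2, −78 to 0 °C
Reagents that add atoms: tert-butyldimethylsilyl trifluoromethanesulfonate, CC(C)(C)[Si](C)(C)OS(=O)(=O)C(F)(F)F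
Why: Silylation of a hindered secondary alcohol with a silyl triflate under non-enolising conditions, so C2 is not at risk. The bulky silyl ether should survive up to step 13 and serves as a face-blocking group in step 12.

Step 5
Reactants: 6 ethyl (2S,3S)-5-(benzyloxy)-3-[(tert-butyldimethylsilyl)oxy]-2-methylpentanoate
Product: 7 (2S,3S)-5-(benzyloxy)-3-[(tert-butyldimethylsilyl)oxy]-2-methylpentanal
Conditions: iBu2AlH (1.1 equiv), CH2Cl2, −78 °C; MeOH, then aq. KNaC4H4O6 (potassium sodium tartrate)
Reagents that add atoms: none
Why: Partial reduction of an ester; the aluminium hemiacetal is stable at −78 °C and releases the aldehyde only on work-up. The aldehyde is used crude and cold to protect the α-centre.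

Step 6
Reactants: 7 (2S,3S)-5-(benzyloxy)-3-[(tert-butyldimethylsilyl)oxy]-2-methylpentanal; 8 tosylmethyl isocyanide
Product: 10 5-[(2S,3S)-5-(benzyloxy)-3-[(tert-butyldimethylsilyl)oxy]pentan-2-yl]-1,3-oxazole, via 4-tosyloxazoline 9 (not isolated)
Conditions: K2CO3, MeOH, rt then 60 °C
Reagents that add atoms: none
Why: van Leusen oxazole synthesis; the isocyanide anion adds to the aldehyde, the alkoxide closes onto the isocyanide carbon to give 9, and loss of sulfinate aromatises. The aldehyde carbon becomes oxazole C5 (future C7a); addition should outrun enolisation, so C7 should be retained.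

Step 7
Reactants: 10 5-[(2S,3S)-5-(benzyloxy)-3-[(tert-butyldimethylsilyl)oxy]pentan-2-yl]-1,3-oxazole
Product: 11 (3S,4S)-3-[(tert-butyldimethylsilyl)oxy]-4-(1,3-oxazol-5-yl)pentan-1-ol
Conditions: H2 (1 atm), Pd/C, EtOAc, rt
Reagents that add atoms: none
Why: Hydrogenolysis of a benzyl ether; the oxazole and the silyl ether should be inert at 1 atm in a neutral aprotic solvent.

Step 8
Reactants: 11 (3S,4S)-3-[(tert-butyldimethylsilyl)oxy]-4-(1,3-oxazol-5-yl)pentan-1-ol
Product: 12 (3S,4S)-3-[(tert-butyldimethylsilyl)oxy]-4-(1,3-oxazol-5-yl)pentanal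
Conditions: Dess–Martin periodinane, NaHCO3, CH2Cl2, 0 °C to rt
Reagents that add atoms: none
Why: Dess–Martin oxidation under buffered, non-basic conditions, which should avoid β-elimination of the silyloxy group from the β-silyloxy aldehyde.

Step 9
Reactants: 12 (3S,4S)-3-[(tert-butyldimethylsilyl)oxy]-4-(1,3-oxazol-5-yl)pentanal; 13 ethyltriphenylphosphonium bromide
Product: 14 5-[(2S,3S,5Z)-3-[(tert-butyldimethylsilyl)oxy]hept-5-en-2-yl]-1,3-oxazole
Conditions: 13, NaN(SiMe3)2, THF, 0 °C; then 12, −78 °C to rt
Reagents that add atoms: none
Why: Wittig olefination with a non-stabilised ylide under lithium-free conditions, which should give mainly the cis alkene. The geometry is immaterial because both alkene carbons become aromatic in step 10.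

Step 10
Reactants: 14 5-[(2S,3S,5Z)-3-[(tert-butyldimethylsilyl)oxy]hept-5-en-2-yl]-1,3-oxazole
Product: 17 (6S,7R)-6-[(tert-butyldimethylsilyl)oxy]-4,7-dimethyl-6,7-dihydro-5H-cyclopenta[c]pyridine, via oxygen-bridged cycloadduct 15 (not isolated), via cyclic hemiaminal 16 (not isolated)
Conditions: DBU (1.5 equiv), 1,2-dichlorobenzene (0.02 M), 180 °C, sealed tube, argon
Reagents that add atoms: none
Why: Intramolecular Kondrat'eva-type oxazole–alkene Diels–Alder reaction followed by dehydrative aromatisation. The oxazole reacts as a 2-azadiene through C2 and C5 and the tethered alkene as the 2π partner; a thermal [4+2] forms C7a–C4a and C3–C4 and gives adduct 15. Ring B closes as the tether ring, five-membered because three carbons separate oxazole C5 from the alkene, and ring A closes as the six-membered ring of the cycloaddition itself. The oxygen bridge of 15 opens by elimination across C7a–C4a to hemiaminal 16, which loses water across C3–C4 with the amidine base as proton shuttle; aromatisation makes the sequence irreversible. The closest known reaction type is the thermal intramolecular oxazole–olefin cycloaddition that gives 4,7-dialkyl-cyclopenta[c]pyridines. No lasting stereocentre is made: the four centres created in 15 (C3, C4, C4a, C7a) all become sp2, so alkene geometry, exo/endo mode and facial course do not matter. Regiochemistry is fixed by the tether, since only C5-to-C4a bonding gives a five-membered ring B; because oxazole C5 bears carbon, loss of water is the only aromatisation path and the C4 methyl stays in place. The selectivity needed is survival of the cis C6/C7 pair, and neither centre has an acidic hydrogen in 14, 15, 16 or 17 (C7 ends at the non-activated 3-position of the pyridine), so the base should leave them alone.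

Step 11
Reactants: 17 (6S,7R)-6-[(tert-butyldimethylsilyl)oxy]-4,7-dimethyl-6,7-dihydro-5H-cyclopenta[c]pyridine
Product: 18 (6S,7R)-6-[(tert-butyldimethylsilyl)oxy]-2,4,7-trimethyl-6,7-dihydro-5H-cyclopenta[c]pyridin-2-ium trifluoromethanesulfonate
Conditions: MeOTf (1.1 equiv), CH2Cl2, 0 °C to rt
Reagents that add atoms: methyl trifluoromethanesulfonate, COS(=O)(=O)C(F)(F)F
Why: N-alkylation of a pyridine (Menshutkin reaction); the ring nitrogen is the only nucleophilic site. The salt carries the N-methyl group and hydrogenates more easily than the free base, and triflate does not poison platinum.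

Step 12
Reactants: 18 (6S,7R)-6-[(tert-butyldimethylsilyl)oxy]-2,4,7-trimethyl-6,7-dihydro-5H-cyclopenta[c]pyridin-2-ium trifluoromethanesulfonate
Product: 19 (4R,4aS,6S,7R,7aR)-6-[(tert-butyldimethylsilyl)oxy]-2,4,7-trimethyloctahydro-1H-cyclopenta[c]pyridine
Conditions: PtO2 (10 mol %), H2 (4 atm), MeOH, rt; aq. NaOH work-up
Reagents that add atoms: none
Why: Heterogeneous hydrogenation of a pyridinium salt; the flat bicycle should adsorb by the face opposite to the C7 methyl and the C6 silyloxy group, and all hydrogens come from the catalyst side. This should set C4 (R), C4a (S) and C7a (R) with H4, H4a and H7a mutually cis and trans to both controller groups.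

Step 13
Reactants: 19 (4R,4aS,6S,7R,7aR)-6-[(tert-butyldimethylsilyl)oxy]-2,4,7-trimethyloctahydro-1H-cyclopenta[c]pyridine
Product: 20 (4R,4aS,6S,7R,7aR)-2,4,7-trimethyloctahydro-1H-cyclopenta[c]pyridin-6-ol
Conditions: HCl (3 M in MeOH), rt to 40 °C; aq. NaOH work-up
Reagents that add atoms: none
Why: Acid methanolysis of a secondary silyl ether; the protonated amine is a spectator and no stereocentre is touched.

Step 14
Reactants: 20 (4R,4aS,6S,7R,7aR)-2,4,7-trimethyloctahydro-1H-cyclopenta[c]pyridin-6-ol
Product: 21 (4R,4aS,7R,7aR)-2,4,7-trimethyloctahydro-6H-cyclopenta[c]pyridin-6-one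
Conditions: (COCl)2, DMSO, CH2Cl2, −78 °C; Et3N, −78 to 0 °C
Reagents that add atoms: none
Why: Swern oxidation, which tolerates tertiary amines. Any partial C7 epimerisation by the amine base is harmless because step 15 equilibrates that centre.

Step 15
Reactants: 21 (4R,4aS,7R,7aR)-2,4,7-trimethyloctahydro-6H-cyclopenta[c]pyridin-6-one
Product: 23 (4R,4aS,6S,7S,7aR)-2,4,7-trimethyloctahydro-1H-cyclopenta[c]pyridin-6-ol (6-epi-incarvilline), via C7-epimerised ketone 22 (not isolated)
Conditions: NaOMe (0.3 equiv), MeOH, rt until equilibrated; then NaBH4, −20 to 0 °C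
Reagents that add atoms: none
Why: Enolate-mediated epimerisation should move the C7 methyl from the concave face, where it is cis to C1 on ring B, to the convex face, the thermodynamically preferred side, giving 22 (7S). NaBH4 should then attack from the convex face, away from ring A, placing the hydroxyl on the concave face (6S) and trans to the C7 methyl, as small hydrides do with 2-alkylcyclopentanones.

Step 16
Reactants: 24 p-coumaric acid (2 equiv)
Product: 25 (1α,2α,3β,4β)-2,4-bis(4-hydroxyphenyl)cyclobutane-1,3-dicarboxylic acid (4,4'-dihydroxy-α-truxillic acid)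
Conditions: hν (medium-pressure mercury lamp, Pyrex filter), finely ground crystals stirred as a suspension in hexane, rt
Reagents that add atoms: p-coumaric acid (the second of the two molecules of 24 that make up the dimer), OC(=O)/C=C/c1ccc(O)cc1
Why: Topochemical [2+2] photodimerisation in the crystal, in which two molecules of 24 join through both alkene carbons; head-to-tail pairs related by an inversion centre should give the centrosymmetric dimer. All four ring C centres are set by the packing.

Step 17
Reactants: 25 (1α,2α,3β,4β)-2,4-bis(4-hydroxyphenyl)cyclobutane-1,3-dicarboxylic acid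
Product: 27 (1α,2α,3β,4β)-2,4-bis[4-(benzyloxy)phenyl]cyclobutane-1,3-dicarboxylic acid, via tetrabenzyl compound 26 (not isolated)
Conditions: BnBr (4.5 equiv), K2CO3, DMF, 50 °C; extractive work-up; crude 26: NaOH, THF/MeOH/H2O, 40 °C; aq. HCl
Reagents that add atoms: benzyl bromide, BrCc1ccccc1
Why: Exhaustive O-alkylation of phenoxides and carboxylates followed by saponification of the two benzyl esters; aryl benzyl ethers are stable to NaOH. The mild hydrolysis should leave the α-carbons of ring C unchanged.

Step 18
Reactants: 23 (4R,4aS,6S,7S,7aR)-2,4,7-trimethyloctahydro-1H-cyclopenta[c]pyridin-6-ol (2.4 equiv); 27 (1α,2α,3β,4β)-2,4-bis[4-(benzyloxy)phenyl]cyclobutane-1,3-dicarboxylic acid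
Product: 28 bis[(4R,4aS,6R,7S,7aR)-2,4,7-trimethyloctahydro-1H-cyclopenta[c]pyridin-6-yl] (1α,2α,3β,4β)-2,4-bis[4-(benzyloxy)phenyl]cyclobutane-1,3-dicarboxylate
Conditions: PPh3, DIAD, THF, 0 °C to rt
Reagents that add atoms: none
Why: Twofold Mitsunobu esterification; each alcohol is activated as an alkoxyphosphonium ion and displaced by carboxylate in an SN2 step, inverting C6 from S to R. The two carboxyl groups of 27 are equivalent, so only one diester can form.

Step 19
Reactants: 28 bis[(4R,4aS,6R,7S,7aR)-2,4,7-trimethyloctahydro-1H-cyclopenta[c]pyridin-6-yl] (1α,2α,3β,4β)-2,4-bis[4-(benzyloxy)phenyl]cyclobutane-1,3-dicarboxylate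
Product: 29 bis[(4R,4aS,6R,7S,7aR)-2,4,7-trimethyloctahydro-1H-cyclopenta[c]pyridin-6-yl] (1α,2α,3β,4β)-2,4-bis(4-hydroxyphenyl)cyclobutane-1,3-dicarboxylate (target, CNP0180864.2)
Conditions: H2 (1 atm), Pd(OH)2/C, MeOH, AcOH (excess), rt; aq. NaHCO3 work-up
Reagents that add atoms: none
Why: Hydrogenolysis of aryl benzyl ethers; acetic acid protonates the amines, which would otherwise slow O-debenzylation on palladium. Esters, ring C and all stereocentres should be unaffected.

## Compound list

1 | ethyl acetoacetate | CCOC(=O)CC(C)=O | starting material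
2 | benzyl chloromethyl ether | ClCOCc1ccccc1 | starting material
3 | ethyl 5-(benzyloxy)-3-oxopentanoate | CCOC(=O)CC(=O)CCOCc1ccccc1 | intermediate
4 | ethyl (3S)-5-(benzyloxy)-3-hydroxypentanoate | CCOC(=O)C[C@@H](O)CCOCc1ccccc1 | intermediate
5 | ethyl (2S,3S)-5-(benzyloxy)-3-hydroxy-2-methylpentanoate | CCOC(=O)[C@@H](C)[C@@H](O)CCOCc1ccccc1 | intermediate
6 | ethyl (2S,3S)-5-(benzyloxy)-3-[(tert-butyldimethylsilyl)oxy]-2-methylpentanoate | CCOC(=O)[C@@H](C)[C@@H](O[Si](C)(C)C(C)(C)C)CCOCc1ccccc1 | intermediate
7 | (2S,3S)-5-(benzyloxy)-3-[(tert-butyldimethylsilyl)oxy]-2-methylpentanal | O=C[C@@H](C)[C@@H](O[Si](C)(C)C(C)(C)C)CCOCc1ccccc1 | intermediate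
8 | tosylmethyl isocyanide (TosMIC) | Cc1ccc(cc1)S(=O)(=O)C[N+]#[C-] | starting material
9 | 5-[(2R,3S)-5-(benzyloxy)-3-[(tert-butyldimethylsilyl)oxy]pentan-2-yl]-4-tosyl-4,5-dihydro-1,3-oxazole (ring centres unspecified) | C[C@H](C1OC=NC1S(=O)(=O)c2ccc(C)cc2)[C@@H](O[Si](C)(C)C(C)(C)C)CCOCc1ccccc1 | intermediate (not isolated)
10 | 5-[(2S,3S)-5-(benzyloxy)-3-[(tert-butyldimethylsilyl)oxy]pentan-2-yl]-1,3-oxazole | C[C@H](c1cnco1)[C@@H](O[Si](C)(C)C(C)(C)C)CCOCc1ccccc1 | intermediate
11 | (3S,4S)-3-[(tert-butyldimethylsilyl)oxy]-4-(1,3-oxazol-5-yl)pentan-1-ol | C[C@H](c1cnco1)[C@@H](O[Si](C)(C)C(C)(C)C)CCO | intermediate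
12 | (3S,4S)-3-[(tert-butyldimethylsilyl)oxy]-4-(1,3-oxazol-5-yl)pentanal | C[C@H](c1cnco1)[C@@H](O[Si](C)(C)C(C)(C)C)CC=O | intermediate
13 | ethyltriphenylphosphonium bromide | CC[P+](c1ccccc1)(c1ccccc1)c1ccccc1.[Br-] | starting material
14 | 5-[(2S,3S,5Z)-3-[(tert-butyldimethylsilyl)oxy]hept-5-en-2-yl]-1,3-oxazole | C[C@H](c1cnco1)[C@@H](O[Si](C)(C)C(C)(C)C)C/C=C\C | intermediate
15 | 6-[(tert-butyldimethylsilyl)oxy]-4,7-dimethyl-3,7a-epoxy-4,4a,5,6,7,7a-hexahydro-3H-cyclopenta[c]pyridine (C6 and C7 as in 14; C3, C4, C4a, C7a transient, unspecified) | C[C@@H]1C23OC(N=C2)C(C)C3C[C@@H]1O[Si](C)(C)C(C)(C)C | intermediate (not isolated)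
16 | 6-[(tert-butyldimethylsilyl)oxy]-4,7-dimethyl-4,5,6,7-tetrahydro-3H-cyclopenta[c]pyridin-3-ol (C6 and C7 as in 14; C3, C4 unspecified) | C[C@@H]1C2=C(C[C@@H]1O[Si](C)(C)C(C)(C)C)C(C)C(O)N=C2 | intermediate (not isolated)
17 | (6S,7R)-6-[(tert-butyldimethylsilyl)oxy]-4,7-dimethyl-6,7-dihydro-5H-cyclopenta[c]pyridine | C[C@@H]1c2cncc(C)c2C[C@@H]1O[Si](C)(C)C(C)(C)C | intermediate
18 | (6S,7R)-6-[(tert-butyldimethylsilyl)oxy]-2,4,7-trimethyl-6,7-dihydro-5H-cyclopenta[c]pyridin-2-ium trifluoromethanesulfonate | C[C@@H]1c2c[n+](C)cc(C)c2C[C@@H]1O[Si](C)(C)C(C)(C)C.[O-]S(=O)(=O)C(F)(F)F | intermediate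
19 | (4R,4aS,6S,7R,7aR)-6-[(tert-butyldimethylsilyl)oxy]-2,4,7-trimethyloctahydro-1H-cyclopenta[c]pyridine | C[C@@H]1[C@@H]2CN(C)C[C@H](C)[C@@H]2C[C@@H]1O[Si](C)(C)C(C)(C)C | intermediate
20 | (4R,4aS,6S,7R,7aR)-2,4,7-trimethyloctahydro-1H-cyclopenta[c]pyridin-6-ol | C[C@@H]1[C@@H]2CN(C)C[C@H](C)[C@@H]2C[C@@H]1O | intermediate
21 | (4R,4aS,7R,7aR)-2,4,7-trimethyloctahydro-6H-cyclopenta[c]pyridin-6-one | C[C@@H]1[C@@H]2CN(C)C[C@H](C)[C@@H]2CC1=O | intermediate
22 | (4R,4aS,7S,7aR)-2,4,7-trimethyloctahydro-6H-cyclopenta[c]pyridin-6-one | C[C@H]1[C@@H]2CN(C)C[C@H](C)[C@@H]2CC1=O | intermediate (not isolated)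
23 | (4R,4aS,6S,7S,7aR)-2,4,7-trimethyloctahydro-1H-cyclopenta[c]pyridin-6-ol (6-epi-incarvilline) | C[C@H]1[C@@H]2CN(C)C[C@H](C)[C@@H]2C[C@@H]1O | intermediate
24 | p-coumaric acid | OC(=O)/C=C/c1ccc(O)cc1 | starting material
25 | (1α,2α,3β,4β)-2,4-bis(4-hydroxyphenyl)cyclobutane-1,3-dicarboxylic acid | OC(=O)[C@H]1[C@H](c2ccc(O)cc2)[C@H](C(=O)O)[C@H]1c1ccc(O)cc1 | intermediate
26 | dibenzyl (1α,2α,3β,4β)-2,4-bis[4-(benzyloxy)phenyl]cyclobutane-1,3-dicarboxylate | O=C(OCc1ccccc1)[C@H]1[C@H](c2ccc(OCc3ccccc3)cc2)[C@H](C(=O)OCc2ccccc2)[C@H]1c1ccc(OCc2ccccc2)cc1 | intermediate (not isolated)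
27 | (1α,2α,3β,4β)-2,4-bis[4-(benzyloxy)phenyl]cyclobutane-1,3-dicarboxylic acid | OC(=O)[C@H]1[C@H](c2ccc(OCc3ccccc3)cc2)[C@H](C(=O)O)[C@H]1c1ccc(OCc2ccccc2)cc1 | intermediate
28 | bis[(4R,4aS,6R,7S,7aR)-2,4,7-trimethyloctahydro-1H-cyclopenta[c]pyridin-6-yl] (1α,2α,3β,4β)-2,4-bis[4-(benzyloxy)phenyl]cyclobutane-1,3-dicarboxylate | C[C@H]1[C@@H]2CN(C)C[C@H](C)[C@@H]2C[C@H]1OC(=O)[C@H]1[C@H](c2ccc(OCc3ccccc3)cc2)[C@H](C(=O)O[C@@H]2C[C@@H]3[C@@H](CN(C)C[C@@H]3C)[C@@H]2C)[C@H]1c1ccc(OCc2ccccc2)cc1 | intermediate
29 | bis[(4R,4aS,6R,7S,7aR)-2,4,7-trimethyloctahydro-1H-cyclopenta[c]pyridin-6-yl] (1α,2α,3β,4β)-2,4-bis(4-hydroxyphenyl)cyclobutane-1,3-dicarboxylate | C[C@H]1[C@@H]2CN(C)C[C@H](C)[C@@H]2C[C@H]1OC(=O)[C@H]1[C@H](c2ccc(O)cc2)[C@H](C(=O)O[C@@H]2C[C@@H]3[C@@H](CN(C)C[C@@H]3C)[C@@H]2C)[C@H]1c1ccc(O)cc1 | target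

## Step count and least certain steps

Total: 19 steps. Longest linear sequence: 17 steps (steps 1 to 15, then 18 and 19). The diacid branch (steps 16 and 17) joins at step 18.

Step 10 (key step). The unactivated 1,2-disubstituted alkene is a poor partner for the electron-rich oxazole, so the cycloaddition may need temperatures at which reversion of the adduct, incomplete dehydration or loss of the silyl group compete. The fallback sets out from aldehyde 12 and returns at 17. Olefination of 12 with Ph3P=CHCO2Et gives ethyl (2E,5S,6S)-5-[(tert-butyldimethylsilyl)oxy]-6-(1,3-oxazol-5-yl)hept-2-enoate F1, whose electron-poor alkene should react in a normal-demand cycloaddition at much lower temperature. The ester also acidifies H4 of the adduct, so the bridge should open easily; heating with DBU in toluene should give pyridine ester F2. Reduction with iBu2AlH gives hydroxymethylpyridine F3; MsCl, Et3N and LiCl convert it into chloromethylpyridine F4; LiBHEt3 reduces the chloride to the C4 methyl of 17.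

Step 6. Enolisation of the α-branched, β-silyloxy aldehyde under K2CO3 in methanol may epimerise C7 or expel the silyloxy group before the isocyanide anion has added. The fallback sets out from ester 6, bypasses aldehyde 7 and returns at 10. Acylation of LiCH2NC by 6 at −78 °C (Schöllkopf oxazole synthesis) gives the enolate of isocyano ketone F5, which closes through oxygen onto the isocyanide carbon and gives 10 on protonation.

Step 12. Face selection on the platinum surface may be incomplete, and partly reduced enamine or iminium intermediates can leave the surface and re-add with scrambling at C4; the silyl ether may also be lost in the acidic medium. The fallback sets out from 17 and returns at 19. The free pyridine is hydrogenated over Rh/Al2O3 in acetic acid under pressure, a catalyst that isomerises less, to give secondary amine F6, which is then N-methylated reductively with formaldehyde and NaBH(OAc)3.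

Step 15. Equilibration at C7 may be incomplete, and hydride delivery may be poorly face-selective because the methyl group now lies on the convex face next to the carbonyl. The fallback sets out from ketone 21, equilibrated to 22 as before, and returns at 28. Reduction with the bulky LiBH(sBu)3, which is steered anti to the adjacent methyl, is aimed at the 6R alcohol incarvilline F7. This epimer needs no inversion and is esterified with retention by carbodiimide coupling (EDC·HCl, DMAP) with 27.

Step 18. Elimination of the activated hindered alcohol to a cyclopentene, or stalling after the first esterification, may compete with the second SN2 displacement by a bulky carboxylate. The fallback sets out from 23 and returns at 28. Mitsunobu inversion with the small and more acidic 4-nitrobenzoic acid gives 4-nitrobenzoate F8; methanolysis with K2CO3 releases incarvilline F7, which is coupled with 27 by EDC·HCl and DMAP with retention.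

## Further compounds

F1 | step 10 | ethyl (2E,5S,6S)-5-[(tert-butyldimethylsilyl)oxy]-6-(1,3-oxazol-5-yl)hept-2-enoate | C[C@H](c1cnco1)[C@@H](O[Si](C)(C)C(C)(C)C)C/C=C/C(=O)OCC
F2 | step 10 | ethyl (6S,7R)-6-[(tert-butyldimethylsilyl)oxy]-7-methyl-6,7-dihydro-5H-cyclopenta[c]pyridine-4-carboxylate | C[C@@H]1c2cncc(C(=O)OCC)c2C[C@@H]1O[Si](C)(C)C(C)(C)C
F3 | step 10 | [(6S,7R)-6-[(tert-butyldimethylsilyl)oxy]-7-methyl-6,7-dihydro-5H-cyclopenta[c]pyridin-4-yl]methanol | C[C@@H]1c2cncc(CO)c2C[C@@H]1O[Si](C)(C)C(C)(C)C
F4 | step 10 | (6S,7R)-6-[(tert-butyldimethylsilyl)oxy]-4-(chloromethyl)-7-methyl-6,7-dihydro-5H-cyclopenta[c]pyridine | C[C@@H]1c2cncc(CCl)c2C[C@@H]1O[Si](C)(C)C(C)(C)C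
F5 | step 6 | (3S,4S)-6-(benzyloxy)-4-[(tert-butyldimethylsilyl)oxy]-1-isocyano-3-methylhexan-2-one | [C-]#[N+]CC(=O)[C@@H](C)[C@@H](O[Si](C)(C)C(C)(C)C)CCOCc1ccccc1
F6 | step 12 | (4R,4aS,6S,7R,7aR)-6-[(tert-butyldimethylsilyl)oxy]-4,7-dimethyloctahydro-1H-cyclopenta[c]pyridine | C[C@@H]1[C@@H]2CNC[C@H](C)[C@@H]2C[C@@H]1O[Si](C)(C)C(C)(C)C
F7 | step 15 | (4R,4aS,6R,7S,7aR)-2,4,7-trimethyloctahydro-1H-cyclopenta[c]pyridin-6-ol (incarvilline) | C[C@H]1[C@@H]2CN(C)C[C@H](C)[C@@H]2C[C@H]1O
F8 | step 18 | (4R,4aS,6R,7S,7aR)-2,4,7-trimethyloctahydro-1H-cyclopenta[c]pyridin-6-yl 4-nitrobenzoate | C[C@H]1[C@@H]2CN(C)C[C@H](C)[C@@H]2C[C@H]1OC(=O)c1ccc(cc1)[N+](=O)[O-]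
A1 | alternative 1 | trans-N,N'-di(quinolin-8-yl)cyclobutane-1,3-dicarboxamide | O=C(Nc1cccc2cccnc12)[C@H]1C[C@H](C(=O)Nc2cccc3cccnc23)C1
A2 | alternative 1 | 1-(benzyloxy)-4-iodobenzene | Ic1ccc(OCc2ccccc2)cc1
A3 | alternative 1 | (1α,2α,3β,4β)-2,4-bis[4-(benzyloxy)phenyl]-N,N'-di(quinolin-8-yl)cyclobutane-1,3-dicarboxamide | O=C(Nc1cccc2cccnc12)[C@H]1[C@H](c2ccc(OCc3ccccc3)cc2)[C@H](C(=O)Nc2cccc3cccnc23)[C@H]1c1ccc(OCc2ccccc2)cc1
A4 | alternative 2 | (5R)-1,3-dimethyl-5-[(2S)-3-oxobutan-2-yl]-5,6-dihydropyridin-2(1H)-one | C[C@H](C(C)=O)[C@@H]1CN(C)C(=O)C(C)=C1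
A5 | alternative 2 | (4R,4aR,7S,7aR)-2,4,7-trimethylhexahydro-1H-cyclopenta[c]pyridine-3,6(2H,4H)-dione | C[C@H]1[C@@H]2CN(C)C(=O)[C@H](C)[C@@H]2CC1=O
A6 | alternative 3 | dimethyl 3,5-bis[4-(benzyloxy)phenyl]pyrrolidine-2,4-dicarboxylate (racemic; 2,3-cis, 3,4-trans, 4,5-cis, 2,5-trans; one enantiomer drawn) | COC(=O)[C@H]1N[C@H](c2ccc(OCc3ccccc3)cc2)[C@H](C(=O)OC)[C@H]1c1ccc(OCc2ccccc2)cc1
A7 | alternative 3 | dimethyl (1α,2α,3β,4β)-2,4-bis[4-(benzyloxy)phenyl]cyclobutane-1,3-dicarboxylate | COC(=O)[C@H]1[C@H](c2ccc(OCc3ccccc3)cc2)[C@H](C(=O)OC)[C@H]1c1ccc(OCc2ccccc2)cc1
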